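**Plan**
1. Numbering: ring A = C1–C2–C3(OTig)–C4(Me, C15)–C5(Me, C14)–C10(H). Ring B = C5–C6–C7(isopropenyl)–C8(=O)–C9(OSen)–C10. β is the face of the C5 methyl. The target is a trans-decalin in which 3α-O, 4β-Me, 7α-isopropenyl and 9α-O are all equatorial.
2. Cuts: first O3–acyl and O9–acyl, then C7–C11. O8/O9 are taken back to a C8=C9 alkene and O3 to a ketone. Last, C9–C10 and C4–C5 are cut together.
3. Enabling feature: the quaternary, methyl-bearing C5 stands between C4 (α to C3=O) and the ring-fusion carbon C10. An open chain with one E-trisubstituted C5=C10 alkene, a C8≡C9 alkyne at one end and a C3=C4 enol silane at the other can therefore fold into ring B and ring A at once.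
4. Forward: the chain is joined from methacrolein (C5, C6, C10, C14), an acetal Grignard reagent (C1–C3), triethyl orthoacetate (C7, C8), a diazophosphonate (C9) and vinylmagnesium bromide (C4, C15). Ring B and then ring A close in the gold step. Ring B is then oxidised, C7 is alkenylated, and the esters go on last.
5. Stereochemistry: the absolute sense at C5/C10 comes from the chiral digold catalyst, the trans fusion from the E-alkene, and C4 from the Z-enol silane. C3 comes from dissolving-metal reduction, C9 from α-face OsO4 addition, and C7 from protonation to the equatorial epimer.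

Key step: step 8

Assumption: the sense of induction of the digold catalyst on this new substrate cannot be predicted. The route is written for the ligand enantiomer that proves to give 15.

**Step 1**
Reactants: 1 methacrolein; 2 2-(2-bromoethyl)-1,3-dioxolane
Product: 4 1-(1,3-dioxolan-2-yl)-4-methylpent-4-en-3-ol (racemic), via dioxolanylethylmagnesium bromide 3 (not isolated)
Conditions: Mg, THF, 25–30 °C; then 1, −78 → 0 °C; aq. work-up
Reagents that add atoms: none
Why: Grignard 1,2-addition to the enal carbonyl is fast at low temperature and gives the secondary allylic alcohol, whose stereocentre is erased in step 2.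

**Step 2**
Reactants: 4 allylic alcohol; 5 triethyl orthoacetate
Product: 6 ethyl (4E)-7-(1,3-dioxolan-2-yl)-4-methylhept-4-enoate
Conditions: 5 (5 equiv), EtCO2H (cat.), 138 °C, EtOH distilled off
Reagents that add atoms: none
Why: The Johnson–Claisen rearrangement runs through a chair with the acetal-bearing chain equatorial, which gives the E-trisubstituted C5=C10 alkene and adds C7 and C8.

**Step 3**
Reactants: 6 ester
Product: 8 2-[(3E)-4-methyloct-3-en-7-yn-1-yl]-1,3-dioxolane, via acetal aldehyde 7 (not isolated)
Conditions: i-Bu2AlH (1.1 equiv), CH2Cl2, −78 °C; then MeOH, K2CO3, dimethyl (1-diazo-2-oxopropyl)phosphonate, −78 °C → rt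
Reagents that add atoms: dimethyl (1-diazo-2-oxopropyl)phosphonate, COP(=O)(OC)C(=[N+]=[N-])C(C)=O
Why: Partial ester reduction followed by Ohira–Bestmann (Seyferth–Gilbert) homologation of the aldehyde released by MeOH is an established one-pot ester-to-alkyne conversion that adds C9 and leaves acetal and alkene alone.

**Step 4**
Reactants: 8 alkyne acetal
Product: 9 (4E)-5-methylnon-4-en-8-ynal
Conditions: 1 M HCl, THF, rt
Reagents that add atoms: water, O
Why: Acid-catalysed acetal hydrolysis frees the C3 aldehyde, and neither the isolated alkene nor the terminal alkyne reacts with dilute acid at room temperature.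

**Step 5**
Reactants: 9 enynal; 10 vinylmagnesium bromide
Product: 11 (6E)-7-methylundeca-1,6-dien-10-yn-3-ol (racemic)
Conditions: 10 (1.2 equiv), THF, −78 °C; aq. work-up
Reagents that add atoms: none
Why: Grignard addition to the aldehyde at −78 °C outruns deprotonation of the alkyne and brings in C4 and C15, and the new carbinol centre is removed in step 6.

**Step 6**
Reactants: 11 allylic alcohol
Product: 12 (6E)-7-methylundeca-1,6-dien-10-yn-3-one
Conditions: Dess–Martin periodinane, CH2Cl2, 0 °C → rt
Reagents that add atoms: none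
Why: Dess–Martin oxidation is mild enough to deliver the polymerisation-prone vinyl ketone without touching alkyne or alkene.

**Step 7**
Reactants: 12 vinyl ketone
Product: 14 (2Z,6E)-3-(tert-butyldimethylsilyloxy)-7-methylundeca-2,6-dien-10-yne, via lithium Z-enolate 13 (not isolated)
Conditions: LiBH(s-Bu)3 (1.05 equiv), THF, −78 °C (12 added slowly); then TBSOTf, −78 → −30 °C; Et3N, pentane, non-oxidative work-up
Reagents that add atoms: tert-butyldimethylsilyl trifluoromethanesulfonate, CC(C)(C)[Si](C)(C)OS(=O)(=O)C(F)(F)F
Why: Conjugate hydride addition to the s-cis vinyl ketone gives the regiodefined Z-enolate, which is O-silylated in situ (reductive enolate trapping); a borohydride is used because metal-catalysed hydrosilylation would also attack the terminal alkyne.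

**Step 8**
Reactants: 14 enyne enol silane
Product: 15 (1R,4aS,8aS)-1,8a-dimethyl-3,4,4a,7,8,8a-hexahydronaphthalen-2(1H)-one (trans-fused; C3 ketone, C8=C9 alkene, 4β-Me equatorial, 5β-Me axial, 10α-H)
Conditions: [DTBM-MeO-BIPHEP](AuCl)2 (5 mol %) of the enantiomeric series that gives (1R,4aS,8aS)-15, AgSbF6 (5 mol %), MeOH (1.5 equiv), m-xylene, −20 °C → rt
Reagents that add atoms: none
Why: Proposed new method: the cationic monovalent gold centre binds the terminal alkyne, C10 of the alkene attacks C9 so that gold ends on C8 and the positive charge on C5, the enol silane carbon C4 captures C5, and MeOH takes up the silyl group and hands back the proton that cleaves the C8–Au bond. The closest known reaction type is the enantioselective gold-catalysed 6-endo-dig polycyclisation of 1,5-enynes ended by phenols, carboxylic acids, sulfonamides or electron-rich arenes, and gold-catalysed carbocyclisations of silyl enol ethers onto alkynes show that such nucleophiles tolerate these catalysts; an enol silane as the last link of the relay is the untested part. Ring B closes 6-endo-dig at the alkyne and ring A closes 6-endo-trig (enol-endo) at the C5 cation. C10 and C5 are set by anti addition across the E-alkene in a chair–chair fold, which places H-10 trans to the C5 methyl, while the alkene face that is attacked, and with it the absolute configuration, is chosen by the chiral pocket of the digold complex. C4 is set by the Z geometry of the enol silane, which puts its methyl group equatorial and cis to the C5 methyl, the epimer that is also the more stable one next to the ketone. The step needs 6-endo in place of 5-endo closure, secured by the C5 methyl (bonding at C10 gives a tertiary cation, bonding at C5 a secondary one), alkene-before-enol-silane attack, secured because direct attack of C4 on the alkyne would need a nine-membered ring, and survival of the enol silane, helped by the bulky TBS group and the small amount of MeOH.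

**Step 9**
Reactants: 15 octalenone
Product: 16 trans-fused 4β,5β-dimethyl-Δ8-octalin-3α-ol (equatorial OH, 10α-H)
Conditions: Li, NH3(l), THF, EtOH, −78 °C; aq. work-up
Reagents that add atoms: none
Why: Dissolving-metal reduction through the ketyl gives the more stable equatorial 3α-alcohol, whereas hydride reagents would be pushed to the α face by the syn-axial C5 methyl and give the axial epimer; the isolated alkene is inert.

**Step 10**
Reactants: 16 alcohol
Product: 17 3α-(tert-butyldimethylsilyloxy)-4β,5β-dimethyl-10αH-Δ8-octalin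
Conditions: TBSCl, imidazole, DMF, rt
Reagents that add atoms: tert-butyldimethylsilyl chloride, CC(C)(C)[Si](C)(C)Cl
Why: Imidazole-promoted silylation masks the only hydroxyl group with an ether that survives oxidation, strong base and DDQ.

**Step 11**
Reactants: 17 silyl ether
Product: 18 3α-(tert-butyldimethylsilyloxy)-4β,5β-dimethyl-10αH-decalin-8α,9α-diol (8-OH axial, 9-OH equatorial)
Conditions: OsO4 (2 mol %), NMO, acetone–H2O, rt
Reagents that add atoms: N-methylmorpholine N-oxide, C[N+]1([O-])CCOCC1; water, O
Why: Catalytic OsO4 syn-dihydroxylation takes place on the α face because the axial C5 methyl covers the β face of ring B, which sets the 9α-oxygen.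

**Step 12**
Reactants: 18 diol
Product: 20 9α-(4-methoxybenzyloxy)-3α-(tert-butyldimethylsilyloxy)-4β,5β-dimethyl-10αH-decalin-8α-ol, via dibutylstannylene acetal 19 (not isolated)
Conditions: Bu2SnO, toluene, reflux (−H2O); then PMBCl, Bu4NI (cat.), 90 °C
Reagents that add atoms: 4-methoxybenzyl chloride, COc1ccc(CCl)cc1
Why: Stannylene-acetal-mediated monoalkylation of a cis-diol on a chair activates the equatorial oxygen, here O9, so that the axial O8–H stays free.

**Step 13**
Reactants: 20 alcohol
Product: 21 9α-(4-methoxybenzyloxy)-3α-(tert-butyldimethylsilyloxy)-4β,5β-dimethyl-10αH-decalin-8-one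
Conditions: Dess–Martin periodinane, CH2Cl2, rt
Reagents that add atoms: none
Why: Dess–Martin oxidation of the single free, axial carbinol gives the C8 ketone, and the equatorial 9α-ether next to it is already the stable epimer.

**Step 14**
Reactants: 21 ketone; 22 2-bromopropene
Product: 23 9α-(4-methoxybenzyloxy)-3α-(tert-butyldimethylsilyloxy)-10αH-eremophil-11-en-8-one (7α-isopropenyl, equatorial)
Conditions: Pd2(dba)3 (2.5 mol %), P(t-Bu)3 (6 mol %), LiN(SiMe3)2 (2.3 equiv), toluene–THF, rt → 50 °C; AcOH, −78 °C
Reagents that add atoms: none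
Why: In this palladium-catalysed α-alkenylation of a ketone enolate the base enolises toward the C7 methylene (C9 is tertiary and alkoxy-substituted), the product rests as its dienolate until the cold acid quench protonates C7 kinetically to the β,γ-enone, and the isopropenyl group takes the equatorial 7α position that is also favoured at equilibrium.

**Step 15**
Reactants: 23 PMB ether
Product: 24 9α-hydroxy-3α-(tert-butyldimethylsilyloxy)-10αH-eremophil-11-en-8-one
Conditions: DDQ, CH2Cl2–pH 7 buffer, 0 °C
Reagents that add atoms: none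
Why: Oxidative PMB cleavage with DDQ is neutral and spares the silyl ether, the isopropenyl group and the epimerisable C7 and C9.

**Step 16**
Reactants: 24 ketol; 25 3-methylbut-2-enoyl chloride (senecioyl chloride)
Product: 26 9α-senecioyloxy-3α-(tert-butyldimethylsilyloxy)-10αH-eremophil-11-en-8-one
Conditions: 25, pyridine, DMAP (cat.), CH2Cl2, 0 °C → rt
Reagents that add atoms: none
Why: DMAP-catalysed acylation meets only one free hydroxyl group, and pyridine in place of a trialkylamine avoids the vinylketene pathway that would move the acyl double bond out of conjugation.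

**Step 17**
Reactants: 26 silyl ether
Product: 27 3α-hydroxy-9α-senecioyloxy-10αH-eremophil-11-en-8-one
Conditions: HF·pyridine, pyridine, THF, 0 °C → rt
Reagents that add atoms: none
Why: Fluoride-driven Si–O cleavage in a buffered, weakly acidic medium avoids the base that could conjugate the isopropenyl group, epimerise C7 or C9 or cleave the ester.

**Step 18**
Reactants: 27 alcohol; 28 (E)-2-methylbut-2-enoyl chloride (tigloyl chloride)
Product: 29 3α-tigloyloxy-9α-senecioyloxy-10αH-eremophil-11-en-8-one, (3R,4R,5R,7S,9S,10R), the target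
Conditions: 28, pyridine, DMAP (cat.), CH2Cl2, 0 °C → rt
Reagents that add atoms: none
Why: DMAP-catalysed acylation of the equatorial 3α-hydroxyl group keeps the E geometry of the acyl chloride and touches no stereocentre.

**Compound list**
1 | methacrolein | C=C(C)C=O | starting material
2 | 2-(2-bromoethyl)-1,3-dioxolane | BrCCC1OCCO1 | starting material
3 | [2-(1,3-dioxolan-2-yl)ethyl]magnesium bromide | Br[Mg]CCC1OCCO1 | intermediate
4 | 1-(1,3-dioxolan-2-yl)-4-methylpent-4-en-3-ol (racemic) | C=C(C)C(O)CCC1OCCO1 | intermediate
5 | triethyl orthoacetate | CC(OCC)(OCC)OCC | starting material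
6 | ethyl (4E)-7-(1,3-dioxolan-2-yl)-4-methylhept-4-enoate | CCOC(=O)CC/C(C)=C/CCC1OCCO1 | intermediate
7 | (4E)-7-(1,3-dioxolan-2-yl)-4-methylhept-4-enal | O=CCC/C(C)=C/CCC1OCCO1 | intermediate
8 | 2-[(3E)-4-methyloct-3-en-7-yn-1-yl]-1,3-dioxolane | C#CCC/C(C)=C/CCC1OCCO1 | intermediate
9 | (4E)-5-methylnon-4-en-8-ynal | C#CCC/C(C)=C/CCC=O | intermediate
10 | vinylmagnesium bromide | C=C[Mg]Br | starting material
11 | (6E)-7-methylundeca-1,6-dien-10-yn-3-ol (racemic) | C#CCC/C(C)=C/CCC(O)C=C | intermediate
12 | (6E)-7-methylundeca-1,6-dien-10-yn-3-one | C#CCC/C(C)=C/CCC(=O)C=C | intermediate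
13 | lithium (2Z,6E)-7-methylundeca-2,6-dien-10-yn-3-olate | C#CCC/C(C)=C/CC/C([O-])=C/C.[Li+] | intermediate
14 | (2Z,6E)-3-(tert-butyldimethylsilyloxy)-7-methylundeca-2,6-dien-10-yne | C#CCC/C(C)=C/CC/C(O[Si](C)(C)C(C)(C)C)=C/C | intermediate
15 | (1R,4aS,8aS)-1,8a-dimethyl-3,4,4a,7,8,8a-hexahydronaphthalen-2(1H)-one | C1C[C@]2(C)[C@@H](C)C(=O)CC[C@H]2C=C1 | intermediate
16 | 4β,5β-dimethyl-10αH-Δ8-octalin-3α-ol | C1C[C@]2(C)[C@@H](C)[C@H](O)CC[C@H]2C=C1 | intermediate
17 | 3α-TBS ether of 16 | C1C[C@]2(C)[C@@H](C)[C@H](O[Si](C)(C)C(C)(C)C)CC[C@H]2C=C1 | intermediate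
18 | 3α-TBSO-4β,5β-dimethyl-10αH-decalin-8α,9α-diol | C1C[C@]2(C)[C@@H](C)[C@H](O[Si](C)(C)C(C)(C)C)CC[C@H]2[C@H](O)[C@@H]1O | intermediate
19 | 8α,9α-O-dibutylstannylene acetal of 18 | C1C[C@]2(C)[C@@H](C)[C@H](O[Si](C)(C)C(C)(C)C)CC[C@H]2[C@H](O3)[C@@H]1O[Sn]3(CCCC)CCCC | intermediate
20 | 9α-PMBO-3α-TBSO-4β,5β-dimethyl-10αH-decalin-8α-ol | C1C[C@]2(C)[C@@H](C)[C@H](O[Si](C)(C)C(C)(C)C)CC[C@H]2[C@H](OCc3ccc(OC)cc3)[C@@H]1O | intermediate
21 | 9α-PMBO-3α-TBSO-4β,5β-dimethyl-10αH-decalin-8-one | C1C[C@]2(C)[C@@H](C)[C@H](O[Si](C)(C)C(C)(C)C)CC[C@H]2[C@H](OCc3ccc(OC)cc3)C1=O | intermediate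
22 | 2-bromopropene | C=C(C)Br | starting material
23 | 9α-PMBO-3α-TBSO-10αH-eremophil-11-en-8-one (7α-isopropenyl) | C=C(C)[C@@H]1C[C@]2(C)[C@@H](C)[C@H](O[Si](C)(C)C(C)(C)C)CC[C@H]2[C@H](OCc3ccc(OC)cc3)C1=O | intermediate
24 | 9α-hydroxy-3α-TBSO-10αH-eremophil-11-en-8-one | C=C(C)[C@@H]1C[C@]2(C)[C@@H](C)[C@H](O[Si](C)(C)C(C)(C)C)CC[C@H]2[C@H](O)C1=O | intermediate
25 | 3-methylbut-2-enoyl chloride | CC(C)=CC(=O)Cl | starting material
26 | 9α-senecioyloxy-3α-TBSO-10αH-eremophil-11-en-8-one | C=C(C)[C@@H]1C[C@]2(C)[C@@H](C)[C@H](O[Si](C)(C)C(C)(C)C)CC[C@H]2[C@H](OC(=O)C=C(C)C)C1=O | intermediate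
27 | 3α-hydroxy-9α-senecioyloxy-10αH-eremophil-11-en-8-one | C=C(C)[C@@H]1C[C@]2(C)[C@@H](C)[C@H](O)CC[C@H]2[C@H](OC(=O)C=C(C)C)C1=O | intermediate
28 | (E)-2-methylbut-2-enoyl chloride | O=C(Cl)/C(C)=C/C | starting material
29 | 3α-tigloyloxy-9α-senecioyloxy-10αH-eremophil-11-en-8-one | C=C(C)[C@@H]1C[C@]2(C)[C@@H](C)[C@H](OC(=O)/C(C)=C/C)CC[C@H]2[C@H](OC(=O)C=C(C)C)C1=O | target

**Total step count:** 18. **Longest linear sequence:** 18 steps (1 → 29).

**Steps most likely to fail**

Step 8. The silyl group may be lost before the cascade starts. The cascade may stop after ring B through proton loss from the C5 cation. The catalyst may also choose poorly between the two alkene faces.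
- The fallback sets out from aldehyde 9 and returns at ketone 15.
- It replaces the enol silane by a 1,3-dicarbonyl carbon nucleophile. This class is already known to trap the cationic intermediates of gold-catalysed enyne cyclisations and to end cation–olefin cyclisations.
- Aldol addition of the lithium enolate of methyl propanoate (LiN(i-Pr)2, THF, −78 °C) gives methyl (6E)-3-hydroxy-2,7-dimethylundec-6-en-10-ynoate F1.
- Dess–Martin oxidation gives methyl (6E)-2,7-dimethyl-3-oxoundec-6-en-10-ynoate F2.
- The same digold catalyst (enantiomer chosen for the C5/C10 configuration of F3), now without alcohol because the enol proton serves the protodeauration, should close both rings to methyl 4,5β-dimethyl-3-oxo-10αH-Δ8-octalin-4-carboxylate F3.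
- Krapcho demethoxycarbonylation (LiCl, wet DMSO, 150 °C) removes the ester, and protonation of the enol leaves the C4 methyl in its more stable equatorial position, which is 15.

Step 14. The new double bond may move into conjugation in the basic medium. A second alkenylation may occur. The coupling may also stall at the hindered enolate.
- The fallback sets out from ketone 21 and returns at 23.
- The zinc enolate (LiN(i-Pr)2, then ZnCl2, THF, −78 °C) adds to acetone to give 7α-(2-hydroxypropan-2-yl)-9α-PMBO-3α-TBSO-4β,5β-dimethyl-10αH-decalin-8-one F4.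
- MsCl/Et3N followed by DBU eliminates to the conjugated 9α-PMBO-3α-TBSO-10αH-eremophil-7(11)-en-8-one F5.
- KN(SiMe3)2 (THF, −78 °C) then removes a γ-proton from a C11 methyl group. Cold AcOH protonates the extended enolate at C7. This is a deconjugative protonation of the pulegone-to-isopulegone kind, and it gives 23.

Step 12. Discrimination between O8 and O9 may be poor because the equatorial O9 is crowded by the ring fusion.
- The fallback sets out from diol 18 and returns at ketone 21. It differentiates the two carbinols by oxidation instead of alkylation.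
- TEMPO (cat.)/PhI(OAc)2 in CH2Cl2 should take the axial C8 carbinol, whose equatorial C–H is exposed, while H-9 is axial and lies under the C5 methyl.
- This gives 9α-hydroxy-3α-TBSO-4β,5β-dimethyl-10αH-decalin-8-one F6.
- Acid-catalysed etherification with 4-methoxybenzyl 2,2,2-trichloroacetimidate and La(OTf)3 (cat.) in toluene then gives 21.

**Further compounds**
F1 | step 8 | methyl (6E)-3-hydroxy-2,7-dimethylundec-6-en-10-ynoate (diastereomer mixture) | C#CCC/C(C)=C/CCC(O)C(C)C(=O)OC
F2 | step 8 | methyl (6E)-2,7-dimethyl-3-oxoundec-6-en-10-ynoate | C#CCC/C(C)=C/CCC(=O)C(C)C(=O)OC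
F3 | step 8 | methyl 4,5β-dimethyl-3-oxo-10αH-Δ8-octalin-4-carboxylate (C4 configuration open, lost on decarboxylation) | C1C[C@]2(C)C(C)(C(=O)OC)C(=O)CC[C@H]2C=C1
F4 | step 14 | 7α-(2-hydroxypropan-2-yl)-9α-PMBO-3α-TBSO-4β,5β-dimethyl-10αH-decalin-8-one | CC(C)(O)[C@@H]1C[C@]2(C)[C@@H](C)[C@H](O[Si](C)(C)C(C)(C)C)CC[C@H]2[C@H](OCc3ccc(OC)cc3)C1=O
F5 | step 14 | 9α-PMBO-3α-TBSO-10αH-eremophil-7(11)-en-8-one | CC(C)=C1C[C@]2(C)[C@@H](C)[C@H](O[Si](C)(C)C(C)(C)C)CC[C@H]2[C@H](OCc3ccc(OC)cc3)C1=O
F6 | step 12 | 9α-hydroxy-3α-TBSO-4β,5β-dimethyl-10αH-decalin-8-one | C1C[C@]2(C)[C@@H](C)[C@H](O[Si](C)(C)C(C)(C)C)CC[C@H]2[C@H](O)C1=O
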